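**Plan**

- Numbering: each chromene is O1, C2, C3, C4, C4a, C5–C8, C8a; the linker is C1'=C2'–C3'(CH3), with C1' on C6 of ring A and C3' on C6 of ring B. The retrosynthesis cuts C1'=C2' (Julia–Kocienski: ring A aldehyde plus ring B sulfone), then O1–C2 and C4–C4a of each pyran (aryl propargyl ether Claisen), then C6–C5 and C8–C8a of ring B.
- Enabling feature: in ring B the oxygens on C7 and C8a are meta and C6, which carries C3', lies next to C7. This is the pattern of a 4-substituted cyclohexane-1,3-dione, so the benzene ring of ring B can be built saturated from a methyl ketone and methyl acrylate.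
- Forward order: C3' chain (steps 1–2), carbocycle of ring B (step 3), aromatisation (steps 4–5), pyran of ring B (steps 6–8), sulfone (steps 9–11); pyran of ring A and formylation (steps 12–14); the halves are joined at the alkene last (step 15).
- Stereochemistry: C3' comes from a catalytic asymmetric conjugate methylation (step 2) and is never enolisable afterwards; it is (R) in 4–18 and (S) in 26 only through a change of CIP priorities. The (E) alkene comes from the Julia–Kocienski step.

Key step: step 3

Assumption: the (S,R_p) antipode of the ferrocenyl bisphosphine is taken as the one that directs methyl to the Re face of C4 of enone 3; should the sense be the opposite, its (R,S_p) mirror image is used under the same conditions.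

**Route**

Step 1
Reactants: 1 (tert-butyldimethylsilyloxy)acetaldehyde; 2 1-(triphenylphosphoranylidene)propan-2-one
Product: 3 (E)-5-(tert-butyldimethylsilyloxy)pent-3-en-2-one
Conditions: CH2Cl2, 23 °C
Reagents that add atoms: none
Why: Wittig olefination of an aldehyde with a ketone-stabilised ylide should give the (E)-enone.

Step 2
Reactants: 3 (E)-5-(tert-butyldimethylsilyloxy)pent-3-en-2-one
Product: 4 (R)-5-(tert-butyldimethylsilyloxy)-4-methylpentan-2-one
Conditions: MeMgBr (1.2 equiv, slow addition), CuBr·SMe2 (5 mol %), (S)-1-[(R_p)-2-(diphenylphosphino)ferrocenyl]ethyldicyclohexylphosphine (6 mol %), tBuOMe, −75 °C; then H2O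
Reagents that add atoms: methylmagnesium bromide, C[Mg]Br
Why: Copper-catalysed asymmetric conjugate addition of a Grignard reagent to an acyclic (E)-enone, in which the chiral bisphosphine–copper complex should deliver methyl to the Re face of C4 and so set the (R) centre that becomes C3', with 1,2-addition held back by the low temperature and slow addition.

Step 3
Reactants: 4 (R)-5-(tert-butyldimethylsilyloxy)-4-methylpentan-2-one; 5 methyl acrylate
Product: 7 4-[(2R)-1-(tert-butyldimethylsilyloxy)propan-2-yl]cyclohexane-1,3-dione (ring C4 epimers), via Michael adduct 6 (not isolated)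
Conditions: KOtBu (2.2 equiv), THF, −10 °C; 5 (1.05 equiv) added over 1 h; −10 → 23 °C; then AcOH, H2O
Reagents that add atoms: none
Why: Under proton-exchanging tert-butoxide the more substituted enolate of 4 (internal CH2) adds to methyl acrylate in a Michael reaction that forms C6–C5, and proton transfer in adduct 6 then gives the methyl-side enolate, which attacks the ester in a Claisen (Dieckmann-type) condensation that forms C8–C8a, loss of methoxide and irreversible deprotonation of the 1,3-dione pulling the sequence forward. The closest known reaction type is the consecutive Michael–Claisen synthesis of 4-substituted cyclohexane-1,3-diones from alkyl methyl ketones and acrylates. The one ring formed, the carbocycle of ring B, closes in a 6-exo-trig mode by attack of the primary enolate carbon on the ester carbonyl. The new ring stereocentre (C4 of the dione, later C6) is under no control, should form as both epimers, is enolisable and disappears on aromatisation, whereas the side-chain centre is β to the ketone, cannot enolise and is carried through unchanged. The selectivity needed is regiochemical, bond formation at the internal methylene and not at the methyl group: the substrate secures it because the internal enolate is the more substituted and more nucleophilic one under equilibrating conditions and because only the internal adduct keeps a free, unhindered acetyl group for ring closure, while slow addition of one equivalent of acrylate limits double addition. The silyl ether is inert to alkoxide and sits too far from the enolate carbon to be eliminated.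

Step 4
Reactants: 7 4-[(2R)-1-(tert-butyldimethylsilyloxy)propan-2-yl]cyclohexane-1,3-dione
Product: 8 tert-butyl{(2R)-2-[2,4-bis(trimethylsilyloxy)cyclohexa-2,4-dien-1-yl]propoxy}dimethylsilane
Conditions: Me3SiOTf (2.3 equiv), Et3N (3 equiv), CH2Cl2, 0 → 23 °C; pentane extraction under N2, used crude
Reagents that add atoms: trimethylsilyl trifluoromethanesulfonate, C[Si](C)(C)OS(=O)(=O)C(F)(F)F
Why: Soft enolisation and double O-silylation of a cyclic 1,3-dione with a silyl triflate and a tertiary amine is a known route to 1,3-bis(silyloxy)cyclohexa-1,3-dienes and leaves the alkyl silyl ether and the non-enolisable side-chain centre alone.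

Step 5
Reactants: 8 tert-butyl{(2R)-2-[2,4-bis(trimethylsilyloxy)cyclohexa-2,4-dien-1-yl]propoxy}dimethylsilane
Product: 10 4-[(2R)-1-(tert-butyldimethylsilyloxy)propan-2-yl]benzene-1,3-diol, via aryl bis(trimethylsilyl) ether 9 (not isolated)
Conditions: DDQ (1.0 equiv), 2,4,6-collidine (1.5 equiv), toluene, 0 → 23 °C; filter; then K2CO3 (0.1 equiv), MeOH, 23 °C
Reagents that add atoms: none
Why: DDQ dehydrogenation of a silyloxy-substituted cyclohexa-1,3-diene (hydride abstraction to an arenium ion stabilised by two silyloxy groups, then proton loss) should aromatise the ring without any metal hydride that could exchange the benzylic C3'–H, and carbonate-catalysed methanolysis then frees the two phenols while the primary alkyl silyl ether stays.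

Step 6
Reactants: 10 4-[(2R)-1-(tert-butyldimethylsilyloxy)propan-2-yl]benzene-1,3-diol; 11 3-chloro-3-methylbut-1-yne
Product: 12 2-[(2R)-1-(tert-butyldimethylsilyloxy)propan-2-yl]-5-[(2-methylbut-3-yn-2-yl)oxy]phenol
Conditions: 11 (1.05 equiv), DBU (1.2 equiv), CuCl2·2H2O (1 mol %), MeCN, −10 → 0 °C, N2
Reagents that add atoms: none
Why: Copper-catalysed O-propargylation of phenols with a tertiary propargylic chloride is sensitive to crowding, so with one equivalent the hydroxyl para to the side chain should react in preference to the one flanked by the branched ortho substituent.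

Step 7
Reactants: 12 2-[(2R)-1-(tert-butyldimethylsilyloxy)propan-2-yl]-5-[(2-methylbut-3-yn-2-yl)oxy]phenol
Product: 13 tert-butyl{(2R)-2-[2-methoxy-4-[(2-methylbut-3-yn-2-yl)oxy]phenyl]propoxy}dimethylsilane
Conditions: MeI (3 equiv), K2CO3 (2 equiv), acetone, 45 °C
Reagents that add atoms: iodomethane, CI
Why: Williamson methylation of the remaining hindered phenol with a small electrophile, under conditions that do not touch the terminal alkyne or the silyl ether.

Step 8
Reactants: 13 tert-butyl{(2R)-2-[2-methoxy-4-[(2-methylbut-3-yn-2-yl)oxy]phenyl]propoxy}dimethylsilane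
Product: 15 tert-butyl{(2R)-2-(7-methoxy-2,2-dimethyl-2H-chromen-6-yl)propoxy}dimethylsilane, via ortho-allenylphenol 14 (not isolated)
Conditions: PhNEt2, 185 °C
Reagents that add atoms: none
Why: Thermal aryl propargyl ether Claisen rearrangement ([3,3] shift, enolisation to the ortho-allenylphenol, [1,5]-hydrogen shift and oxa-6π electrocyclisation) should give the 2,2-dimethyl-2H-chromene at the ortho carbon para to methoxy, because the other ortho carbon lies between two oxygen substituents and is further crowded by buttressing from the neighbouring side chain.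

Step 9
Reactants: 15 tert-butyl{(2R)-2-(7-methoxy-2,2-dimethyl-2H-chromen-6-yl)propoxy}dimethylsilane
Product: 16 (2R)-2-(7-methoxy-2,2-dimethyl-2H-chromen-6-yl)propan-1-ol
Conditions: Bu4NF (1.2 equiv), THF, 0 → 23 °C; then H2O
Reagents that add atoms: none
Why: Fluoride cleavage of the primary silyl ether avoids the acid to which the electron-rich chromene double bond is sensitive.

Step 10
Reactants: 16 (2R)-2-(7-methoxy-2,2-dimethyl-2H-chromen-6-yl)propan-1-ol
Product: 17 5-{[(2R)-2-(7-methoxy-2,2-dimethyl-2H-chromen-6-yl)propyl]sulfanyl}-1-phenyl-1H-tetrazole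
Conditions: 1-phenyl-1H-tetrazole-5-thiol (1.3 equiv), PPh3 (1.3 equiv), DIAD (1.3 equiv), THF, 0 → 23 °C
Reagents that add atoms: 1-phenyl-1H-tetrazole-5-thiol, Sc1nnnn1-c1ccccc1
Why: Mitsunobu thioetherification of a primary alcohol with an acidic heteroaryl thiol, in which the stereocentre is one carbon away from the reacting centre and is not involved.

Step 11
Reactants: 17 5-{[(2R)-2-(7-methoxy-2,2-dimethyl-2H-chromen-6-yl)propyl]sulfanyl}-1-phenyl-1H-tetrazole
Product: 18 5-{[(2R)-2-(7-methoxy-2,2-dimethyl-2H-chromen-6-yl)propyl]sulfonyl}-1-phenyl-1H-tetrazole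
Conditions: (NH4)6Mo7O24·4H2O (10 mol %), 30% aq. H2O2 (6 equiv), EtOH, 0 → 23 °C
Reagents that add atoms: hydrogen peroxide, OO
Why: Molybdate-catalysed peroxide oxidation takes the sulfide through the sulfoxide to the sulfone and is selective for sulfur over alkenes, so the chromene double bond should survive.

Step 12
Reactants: 19 4-bromo-3-methoxyphenol; 11 3-chloro-3-methylbut-1-yne
Product: 20 1-bromo-2-methoxy-4-[(2-methylbut-3-yn-2-yl)oxy]benzene
Conditions: 11 (1.2 equiv), DBU (1.3 equiv), CuCl2·2H2O (1 mol %), MeCN, 0 °C, N2
Reagents that add atoms: none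
Why: The same copper-catalysed O-propargylation as in step 6, here on a single phenol.

Step 13
Reactants: 20 1-bromo-2-methoxy-4-[(2-methylbut-3-yn-2-yl)oxy]benzene
Product: 22 6-bromo-7-methoxy-2,2-dimethyl-2H-chromene, via ortho-allenylphenol 21 (not isolated)
Conditions: PhNEt2, 185 °C
Reagents that add atoms: none
Why: The aryl propargyl ether Claisen cascade of step 8 should again close at the ortho carbon para to methoxy, the bromine pressing the methoxy group toward the other ortho position.

Step 14
Reactants: 22 6-bromo-7-methoxy-2,2-dimethyl-2H-chromene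
Product: 24 7-methoxy-2,2-dimethyl-2H-chromene-6-carbaldehyde, via aryllithium 23 (not isolated)
Conditions: n-BuLi (1.05 equiv), THF, −78 °C; then DMF (3 equiv), −78 → 0 °C; then H2O
Reagents that add atoms: N,N-dimethylformamide, CN(C)C=O
Why: Bromine–lithium exchange at −78 °C is faster than any attack on the chromene, and the aryllithium is formylated by DMF through a hemiaminal alkoxide that releases the aldehyde only on work-up.

Step 15
Reactants: 18 5-{[(2R)-2-(7-methoxy-2,2-dimethyl-2H-chromen-6-yl)propyl]sulfonyl}-1-phenyl-1H-tetrazole; 24 7-methoxy-2,2-dimethyl-2H-chromene-6-carbaldehyde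
Product: 26 7-methoxy-6-[(1E,3S)-3-(7-methoxy-2,2-dimethyl-2H-chromen-6-yl)but-1-en-1-yl]-2,2-dimethyl-2H-chromene (target), via potassium sulfonyl carbanion 25 (not isolated)
Conditions: 18 (1.1 equiv), KN(SiMe3)2 (1.05 equiv), DME, −60 °C, 20 min; then 24 (1.0 equiv), −60 → 23 °C; then H2O
Reagents that add atoms: none
Why: Julia–Kocienski olefination, in which the metalated phenyltetrazolyl sulfone adds to the aromatic aldehyde and Smiles rearrangement with loss of SO2 and tetrazololate should give the (E) alkene favoured by aryl aldehydes and a potassium counter-ion in DME, the base being kept below the amount of sulfone so that the allylic, benzylic C3'–H of the product is not deprotonated.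

**Compound list**

1 | (tert-butyldimethylsilyloxy)acetaldehyde | O=CCO[Si](C)(C)C(C)(C)C | starting material
2 | 1-(triphenylphosphoranylidene)propan-2-one | CC(=O)C=P(c1ccccc1)(c1ccccc1)c1ccccc1 | starting material
3 | (E)-5-(tert-butyldimethylsilyloxy)pent-3-en-2-one | CC(=O)/C=C/CO[Si](C)(C)C(C)(C)C | intermediate
4 | (R)-5-(tert-butyldimethylsilyloxy)-4-methylpentan-2-one | CC(=O)C[C@@H](C)CO[Si](C)(C)C(C)(C)C | intermediate
5 | methyl acrylate | C=CC(=O)OC | starting material
6 | methyl (5R)-4-acetyl-6-(tert-butyldimethylsilyloxy)-5-methylhexanoate (C4 epimers) | COC(=O)CCC(C(C)=O)[C@@H](C)CO[Si](C)(C)C(C)(C)C | intermediate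
7 | 4-[(2R)-1-(tert-butyldimethylsilyloxy)propan-2-yl]cyclohexane-1,3-dione (ring C4 epimers) | O=C1CC(=O)C([C@@H](C)CO[Si](C)(C)C(C)(C)C)CC1 | intermediate
8 | tert-butyl{(2R)-2-[2,4-bis(trimethylsilyloxy)cyclohexa-2,4-dien-1-yl]propoxy}dimethylsilane (ring C1 epimers; one diene regioisomer drawn, the other converges in step 5) | C[Si](C)(C)OC1=CC(O[Si](C)(C)C)=CCC1[C@@H](C)CO[Si](C)(C)C(C)(C)C | intermediate
9 | tert-butyl{(2R)-2-[2,4-bis(trimethylsilyloxy)phenyl]propoxy}dimethylsilane | C[Si](C)(C)Oc1ccc([C@@H](C)CO[Si](C)(C)C(C)(C)C)c(O[Si](C)(C)C)c1 | intermediate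
10 | 4-[(2R)-1-(tert-butyldimethylsilyloxy)propan-2-yl]benzene-1,3-diol | Oc1ccc([C@@H](C)CO[Si](C)(C)C(C)(C)C)c(O)c1 | intermediate
11 | 3-chloro-3-methylbut-1-yne | C#CC(C)(C)Cl | starting material
12 | 2-[(2R)-1-(tert-butyldimethylsilyloxy)propan-2-yl]-5-[(2-methylbut-3-yn-2-yl)oxy]phenol | C#CC(C)(C)Oc1ccc([C@@H](C)CO[Si](C)(C)C(C)(C)C)c(O)c1 | intermediate
13 | tert-butyl{(2R)-2-[2-methoxy-4-[(2-methylbut-3-yn-2-yl)oxy]phenyl]propoxy}dimethylsilane | C#CC(C)(C)Oc1ccc([C@@H](C)CO[Si](C)(C)C(C)(C)C)c(OC)c1 | intermediate
14 | 4-[(2R)-1-(tert-butyldimethylsilyloxy)propan-2-yl]-5-methoxy-2-(3-methylbuta-1,2-dien-1-yl)phenol | CC(C)=C=Cc1cc([C@@H](C)CO[Si](C)(C)C(C)(C)C)c(OC)cc1O | intermediate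
15 | tert-butyl{(2R)-2-(7-methoxy-2,2-dimethyl-2H-chromen-6-yl)propoxy}dimethylsilane | COc1cc2c(cc1[C@@H](C)CO[Si](C)(C)C(C)(C)C)C=CC(C)(C)O2 | intermediate
16 | (2R)-2-(7-methoxy-2,2-dimethyl-2H-chromen-6-yl)propan-1-ol | COc1cc2c(cc1[C@@H](C)CO)C=CC(C)(C)O2 | intermediate
17 | 5-{[(2R)-2-(7-methoxy-2,2-dimethyl-2H-chromen-6-yl)propyl]sulfanyl}-1-phenyl-1H-tetrazole | COc1cc2c(cc1[C@@H](C)CSc1nnnn1-c1ccccc1)C=CC(C)(C)O2 | intermediate
18 | 5-{[(2R)-2-(7-methoxy-2,2-dimethyl-2H-chromen-6-yl)propyl]sulfonyl}-1-phenyl-1H-tetrazole | COc1cc2c(cc1[C@@H](C)CS(=O)(=O)c1nnnn1-c1ccccc1)C=CC(C)(C)O2 | intermediate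
19 | 4-bromo-3-methoxyphenol | COc1cc(O)ccc1Br | starting material
20 | 1-bromo-2-methoxy-4-[(2-methylbut-3-yn-2-yl)oxy]benzene | C#CC(C)(C)Oc1ccc(Br)c(OC)c1 | intermediate
21 | 4-bromo-5-methoxy-2-(3-methylbuta-1,2-dien-1-yl)phenol | CC(C)=C=Cc1cc(Br)c(OC)cc1O | intermediate
22 | 6-bromo-7-methoxy-2,2-dimethyl-2H-chromene | COc1cc2c(cc1Br)C=CC(C)(C)O2 | intermediate
23 | (7-methoxy-2,2-dimethyl-2H-chromen-6-yl)lithium | COc1cc2c(cc1[Li])C=CC(C)(C)O2 | intermediate
24 | 7-methoxy-2,2-dimethyl-2H-chromene-6-carbaldehyde | COc1cc2c(cc1C=O)C=CC(C)(C)O2 | intermediate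
25 | potassium salt of sulfone 18 deprotonated at the carbon next to sulfur | COc1cc2c(cc1[C@@H](C)[CH-]S(=O)(=O)c1nnnn1-c1ccccc1)C=CC(C)(C)O2.[K+] | intermediate
26 | 7-methoxy-6-[(1E,3S)-3-(7-methoxy-2,2-dimethyl-2H-chromen-6-yl)but-1-en-1-yl]-2,2-dimethyl-2H-chromene (CNP0212142.1) | COc1cc2c(cc1/C=C/[C@H](C)c1cc3c(cc1OC)OC(C)(C)C=C3)C=CC(C)(C)O2 | target

**Count**

Total steps: 15. Longest linear sequence: 12 steps (steps 1–11, then step 15); the ring A branch is steps 12–14.

**Steps most likely to fail, with fallbacks**

Step 3 (key step). The first carbon–carbon bond may form with loss of regiocontrol (attack through the methyl-side enolate), a second acrylate may add, or the acrylate may oligomerise under alkoxide. All of these divert material from the 4-substituted dione. The fallback generates the internal enolate regiospecifically instead of by equilibration. It sets out from enone 3: the conjugate methylation of step 2 is run as before, but the magnesium enolate is trapped with Me3SiCl and Et3N to give tert-butyldimethyl{[(2R)-2-methyl-4-(trimethylsilyloxy)pent-3-en-1-yl]oxy}silane F1. MeLi in THF at 0 °C should release the lithium enolate with its double bond fixed on the internal side. Conjugate addition of this enolate to methyl acrylate 5 at −78 °C and a proton quench should give keto ester 6, here isolated. KOtBu in THF then effects the same Claisen closure, and the route is rejoined at dione 7.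

Step 6. Discrimination between the two phenolic hydroxyls may be insufficient, so that etherification also occurs at the hindered oxygen or at both. The fallback replaces direct differentiation by a protect–methylate–release sequence and sets out from resorcinol 10. Pivaloyl chloride (1.0 equiv) with pyridine in CH2Cl2 at −20 °C should acylate the unhindered hydroxyl to give 4-[(2R)-1-(tert-butyldimethylsilyloxy)propan-2-yl]-3-hydroxyphenyl 2,2-dimethylpropanoate F2; any wrongly acylated or doubly acylated material can be returned to 10 by methanolysis. MeI and K2CO3 in acetone then give 4-[(2R)-1-(tert-butyldimethylsilyloxy)propan-2-yl]-3-methoxyphenyl 2,2-dimethylpropanoate F3. K2CO3 in MeOH cleaves the aryl ester without touching the alkyl silyl ether and gives 4-[(2R)-1-(tert-butyldimethylsilyloxy)propan-2-yl]-3-methoxyphenol F4. Propargylation of this single phenol with 11 under the conditions of step 12 comes back to the route at 13.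

Step 2. Facial selectivity may be poor, or 1,2-addition may compete, because the silyloxy group sits next to the carbon that receives methyl. The fallback sets the centre on a thioester, the acceptor class with the strongest record for methyl Grignard additions, and introduces the acetyl group afterwards. It sets out from aldehyde 1: Wittig olefination with S-ethyl 2-(triphenylphosphoranylidene)ethanethioate should give S-ethyl (2E)-4-(tert-butyldimethylsilyloxy)but-2-enethioate F5. MeMgBr with CuBr·SMe2 and the same ferrocenyl bisphosphine in tBuOMe at −75 °C should give S-ethyl (3R)-4-(tert-butyldimethylsilyloxy)-3-methylbutanethioate F6. Me2CuLi in Et2O at −78 °C converts the thioester into the methyl ketone, and the route is rejoined at 4.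

**Further compounds**

F1 | step 3 | tert-butyldimethyl{[(2R)-2-methyl-4-(trimethylsilyloxy)pent-3-en-1-yl]oxy}silane | CC(O[Si](C)(C)C)=C[C@@H](C)CO[Si](C)(C)C(C)(C)C
F2 | step 6 | 4-[(2R)-1-(tert-butyldimethylsilyloxy)propan-2-yl]-3-hydroxyphenyl 2,2-dimethylpropanoate | CC(C)(C)C(=O)Oc1ccc([C@@H](C)CO[Si](C)(C)C(C)(C)C)c(O)c1
F3 | step 6 | 4-[(2R)-1-(tert-butyldimethylsilyloxy)propan-2-yl]-3-methoxyphenyl 2,2-dimethylpropanoate | CC(C)(C)C(=O)Oc1ccc([C@@H](C)CO[Si](C)(C)C(C)(C)C)c(OC)c1
F4 | step 6 | 4-[(2R)-1-(tert-butyldimethylsilyloxy)propan-2-yl]-3-methoxyphenol | Oc1ccc([C@@H](C)CO[Si](C)(C)C(C)(C)C)c(OC)c1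
F5 | step 2 | S-ethyl (2E)-4-(tert-butyldimethylsilyloxy)but-2-enethioate | CCSC(=O)/C=C/CO[Si](C)(C)C(C)(C)C
F6 | step 2 | S-ethyl (3R)-4-(tert-butyldimethylsilyloxy)-3-methylbutanethioate | CCSC(=O)C[C@@H](C)CO[Si](C)(C)C(C)(C)C
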